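**Plan**

- Retrosynthesis: the C10–O angelate and C6–O aroate bonds are cut first, then C8–CH3 and C4–isopropyl, then the C4–C5 bond of ring A. This leads back to achiral 2-methyl-2-(3-oxopropyl)cycloheptane-1,3-dione, made from cycloheptane-1,3-dione, iodomethane and acrolein.
- Enabling feature: quaternary C1 lies between oxygen-bearing C10 and ring-fusion carbon C5, so both can be the enantiotopic carbonyls of a ring B 1,3-dione; C4 ends a three-carbon arm on C1 and can serve as an acyl-anion carbon.
- Forward: ring B is purchased, C1 is quaternised, and ring A is closed by a carbene-catalysed benzoin reaction. C4–C6 are then adjusted (dehydration, reduction, hydroboration, isopropyl addition), ring B is desaturated and methylated, and the two esters go on last.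
- Stereochemistry: C1 from the chiral triazolium catalyst; C5 and C6 together from one syn hydroboration on the α face (trans ring fusion); C4 from α-face organocerium addition; C10 from a CBS reduction; the Z alkene from angelic acid.
- Numbering used throughout: C1 (quaternary, CH3), C2, C3, C4 (carbinol, isopropyl), C5 (ring-fusion CH), C6 (aroyloxy), C7, C8(CH3)=C9, C10 (angeloyloxy); ring A = C1–C5, ring B = C1, C5–C10; β = face of the C1 methyl.

Key step: step 3

Assumption: one enantiomer of the triazolium salt is taken to select the ring carbonyl that gives (1S)-6; both enantiomers are equally available, and which one does so is to be established on the first run.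

**Route**

Step 1
Reactants: 1 cycloheptane-1,3-dione; 2 iodomethane
Product: 3 2-methylcycloheptane-1,3-dione
Conditions: MeI (1.05 equiv), K2CO3, acetone, 56 °C
Reagents that add atoms: none
Why: C-alkylation of the 1,3-diketone enolate (SN2 on MeI) is favoured for the largely diketo seven-membered dione, and near-stoichiometric MeI limits double methylation.

Step 2
Reactants: 3 2-methylcycloheptane-1,3-dione; 4 acrolein
Product: 5 2-methyl-2-(3-oxopropyl)cycloheptane-1,3-dione
Conditions: acrolein (1.5 equiv), Et3N (0.1 equiv), MeCN, 0 → 23 °C
Reagents that add atoms: none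
Why: Amine-catalysed Michael addition of the 2-substituted 1,3-diketone to acrolein creates quaternary C1, which stays achiral because the two ring carbonyls are equivalent.

Step 3
Reactants: 5 2-methyl-2-(3-oxopropyl)cycloheptane-1,3-dione
Product: 6 (1S,5R)-5-hydroxy-1-methylperhydroazulene-4,10-dione (route numbering; cis-fused ketol with 5-OH and 1-CH3 both β)
Conditions: cis-2-(pentafluorophenyl)-5a,10b-dihydro-4H,6H-indeno[2,1-b][1,2,4]triazolo[4,3-d][1,4]oxazin-2-ium tetrafluoroborate (10 mol %) of the handedness that delivers (1S)-6, Et3N (10 mol %), toluene, 23 °C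
Reagents that add atoms: none
Why: Deprotonation of the triazolium salt gives the carbene, which adds to the aldehyde carbon C4; proton transfer gives the Breslow intermediate, which attacks the C5 carbonyl, and the carbene is expelled from the adduct to leave the C4 ketone and the C5 tertiary alcohol. The closest known reaction type is the carbene-catalysed intramolecular crossed aldehyde–ketone benzoin reaction in its desymmetrising form on 2,2-disubstituted cyclic 1,3-diketones. Ring A closes by 5-exo-trig attack on the carbonyl carbon. C1 becomes stereogenic through the catalyst's choice between the two enantiotopic ring carbonyls, and C5 follows from the three-atom tether, which can only reach the carbonyl from its own side and so gives the cis-fused ketol. The step needs chemoselectivity and enantiotopic-group selectivity: the first is built into a substrate with a single aldehyde as acyl-anion donor and only ketones as acceptors, the second is supplied by the aminoindanol backbone of the catalyst, and the weak amine base keeps aldol pathways slow.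

Step 4
Reactants: 6 cis-fused ketol
Product: 7 (1S)-1-methyl-2,3,7,8-tetrahydroazulene-type enedione (route numbering; C4 ketone conjugated to C5=C6 and C10 ketone)
Conditions: Burgess reagent (1.5 equiv), toluene, 70 °C
Reagents that add atoms: none
Why: Burgess dehydration (syn elimination through the sulfamate ester) can only take a hydrogen from C6, because C1 and the C4 carbonyl carbon carry none, so only the C5=C6 enone can form and the C5 centre is erased on purpose.

Step 5
Reactants: 7 enedione
Product: 8 (1S)-10,10-ethylenedioxy enone (route numbering; dioxolane at C10 and C4 ketone conjugated to C5=C6)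
Conditions: ethylene glycol (5 equiv), p-TsOH·H2O (10 mol %), 4 Å MS, CH2Cl2, 23 °C
Reagents that add atoms: ethylene glycol, OCCO
Why: Acid-catalysed ketalisation is much faster at a saturated ketone than at a conjugated one, the standard way to tell such a pair apart, so C10 is masked against borane and organometallic reagents.

Step 6
Reactants: 8 enone ketal
Product: 9 (1S,4S)-allylic alcohol (route numbering; 4β-OH with C5=C6 and C10 dioxolane)
Conditions: (R)-2-methyl-CBS-oxazaborolidine (0.2 equiv), BH3·SMe2 (0.7 equiv), THF, −20 °C; MeOH
Reagents that add atoms: none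
Why: Corey–Bakshi–Shibata reduction gives 1,2-hydride delivery to the s-cis enone with the fully substituted alkenyl carbon C5 as the large group, so the (R)-catalyst should place the hydroxyl on the β face (4S), where it will steer the next step.

Step 7
Reactants: 9 allylic alcohol
Product: 11 (1S,4S,5S,6S)-10,10-ethylenedioxy-1-methylperhydroazulene-4,6-diol (route numbering; 4β-OH 5α-H 6α-OH), via alkylborane 10 (not isolated)
Conditions: BH3·THF (3 equiv), THF, 0 → 23 °C; then NaOH (3 M), H2O2 (30 %), 0 → 23 °C
Reagents that add atoms: hydrogen peroxide, OO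
Why: Hydroboration–oxidation puts boron on the less substituted C6 and hydrogen on C5 in one syn addition from the α face, anti to both the C1 methyl and the allylic 4β-oxygen, so the trans ring fusion (5α-H) and the 6α-oxygen are set together and C–B oxidation proceeds with retention.

Step 8
Reactants: 11 diol
Product: 12 (1S,4S,5R,6S)-6-(tert-butyldimethylsilyloxy)-10,10-ethylenedioxy-1-methylperhydroazulen-4-ol (route numbering; same spatial arrangement as 11)
Conditions: TBSCl (1.1 equiv), imidazole, DMF, 0 °C
Reagents that add atoms: tert-butyldimethylsilyl chloride, CC(C)(C)[Si](C)(C)Cl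
Why: Silylation is sterically selective for the equatorial 6α-hydroxyl, because the 4β-hydroxyl is flanked by the cis C5–C6 bond and the syn-1,3 angular methyl.

Step 9
Reactants: 12 mono-silyl ether
Product: 13 (1S,5S,6S)-6-(tert-butyldimethylsilyloxy)-10,10-ethylenedioxy-1-methylperhydroazulen-4-one (route numbering; trans-fused with 5α-H)
Conditions: Dess–Martin periodinane (1.5 equiv), NaHCO3, CH2Cl2, 0 → 23 °C; used without chromatography
Reagents that add atoms: none
Why: Dess–Martin oxidation works on hindered secondary alcohols under buffered, non-basic conditions that should neither epimerise the adjacent C5–H nor eliminate the β-silyloxy group.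

Step 10
Reactants: 13 ketone; 14 isopropylmagnesium chloride
Product: 15 (1S,4R,5S,6S)-6-(tert-butyldimethylsilyloxy)-10,10-ethylenedioxy-4-isopropyl-1-methylperhydroazulen-4-ol (route numbering; 4β-OH 4α-isopropyl)
Conditions: iPrMgCl (3.0 equiv), CeCl3 (3.3 equiv), THF, −78 → −40 °C; aq. NH4Cl
Reagents that add atoms: none
Why: Organocerium 1,2-addition has low basicity, which suppresses enolisation, reduction and β-elimination, and the reagent should approach C4 from the α face, anti to the cis-vicinal C5–C6 bond and the angular methyl, to give the 4β-hydroxy-4α-isopropyl centre.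

Step 11
Reactants: 15 tertiary alcohol
Product: 16 (1S,4R,5S,6S)-4,6-dihydroxy-4-isopropyl-1-methylperhydroazulen-10-one (route numbering; 4β-OH 6α-OH)
Conditions: 2 M HCl, THF, 23 °C
Reagents that add atoms: water, O
Why: Aqueous acid hydrolysis removes the dioxolane and the silyl ether in one operation, and the tertiary alcohol, which has no carbonyl β to it, should tolerate dilute acid at room temperature.

Step 12
Reactants: 17 4-hydroxybenzoic acid
Product: 19 4-(tert-butyldimethylsilyloxy)benzoic acid, via bis-silyl derivative 18 (not isolated)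
Conditions: TBSCl (2.2 equiv), imidazole, DMF, 23 °C; then AcOH/THF/H2O (3:1:1), 23 °C
Reagents that add atoms: tert-butyldimethylsilyl chloride, CC(C)(C)[Si](C)(C)Cl
Why: Silylation of both hydroxyls followed by selective hydrolysis of the labile silyl ester leaves the phenol protected as its silyl ether.

Step 13
Reactants: 16 diol ketone; 19 4-(tert-butyldimethylsilyloxy)benzoic acid
Product: 20 (1S,4R,5S,6S)-4-hydroxy-4-isopropyl-1-methyl-10-oxoperhydroazulen-6-yl 4-(tert-butyldimethylsilyloxy)benzoate (route numbering)
Conditions: 19 (1.5 equiv), EDC·HCl (1.8 equiv), DMAP (0.5 equiv), CH2Cl2, 23 °C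
Reagents that add atoms: none
Why: Carbodiimide/DMAP (Steglich) esterification acylates only the secondary C6 hydroxyl, the tertiary C4 hydroxyl being inert, and the ester also protects C6–OH from the oxidant used next.

Step 14
Reactants: 20 keto ester
Product: 21 C8=C9 enone of 20 (route numbering; (1S,4R,5S,6S) with C10 ketone conjugated to C8=C9)
Conditions: IBX (2.0 equiv), toluene/DMSO (2:1), 70 °C
Reagents that add atoms: none
Why: IBX-mediated α,β-dehydrogenation of the ketone can only run towards C9 because C1 is quaternary, so the C8=C9 enone is the only possible product.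

Step 15
Reactants: 21 enone; 22 methyllithium
Product: 23 8-methyl ketone (route numbering; (1S,4R,5S,6S) with C8 as a mixture of epimers)
Conditions: MeLi (6 equiv), CuI (3 equiv), Et2O, −20 °C; then 21, −78 → −30 °C; aq. NH4Cl
Reagents that add atoms: none
Why: Conjugate addition of the Gilman cuprate to the cycloheptenone places the methyl on C8, the new C8 centre is irrelevant because it becomes sp2 in the next step, and the aryl ester is not attacked by the cuprate at low temperature.

Step 16
Reactants: 23 8-methyl ketone
Product: 24 8-methyl enone (route numbering; (1S,4R,5S,6S) with C8(CH3)=C9–C10=O)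
Conditions: IBX (2.5 equiv), toluene/DMSO (2:1), 75 °C
Reagents that add atoms: none
Why: A second IBX dehydrogenation, again regiodefined by quaternary C1, restores the C8=C9 double bond, now carrying the methyl group.

Step 17
Reactants: 24 8-methyl enone
Product: 25 (1S,4R,5S,6S,10R)-allylic alcohol (route numbering; 10α-OH with C8(CH3)=C9 and 6α-aroyloxy)
Conditions: (S)-2-methyl-CBS-oxazaborolidine (1.0 equiv), BH3·SMe2 (2.5 equiv), THF, −40 → −20 °C; MeOH
Reagents that add atoms: none
Why: Corey–Bakshi–Shibata reduction is 1,2-selective for enones, and with quaternary C1 as the large group and the C9 alkenyl CH as the small one the (S)-catalyst should deliver hydride to the β face of C10 and give the 10α-alcohol, overriding the substrate's likely preference for attack anti to the angular methyl.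

Step 18
Reactants: 25 allylic alcohol; 26 angelic acid ((Z)-2-methylbut-2-enoic acid)
Product: 28 silyl-protected target (route numbering; (1S,4R,5S,6S,10R) 10-angelate 6-[4-(tert-butyldimethylsilyloxy)benzoate]), via mixed anhydride 27 (not isolated)
Conditions: 26 (3 equiv), 2,4,6-trichlorobenzoyl chloride (3 equiv), Et3N (6 equiv), toluene, 23 °C; then 25, 80 °C
Reagents that add atoms: none
Why: In this Yamaguchi-type esterification the hindered trichlorobenzoyl carbonyl directs the alcohol to the angeloyl carbonyl, leaving out nucleophilic catalysts should preserve the Z double bond, and the tertiary hydroxyl does not react.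

Step 19
Reactants: 28 silyl-protected target
Product: 29 CNP0273650.2 ((1S,4R,5S,6S,10R) in route numbering)
Conditions: TBAF (1.2 equiv), AcOH (1.2 equiv), THF, 0 °C
Reagents that add atoms: none
Why: Fluoride cleaves the aryl silyl ether much faster than it touches the esters, and acetic acid buffering should prevent acyl transfer or Z/E isomerisation of the angelate.

**Compound list**

1 | cycloheptane-1,3-dione | O=C1CCCCC(=O)C1 | starting material
2 | iodomethane | CI | starting material
3 | 2-methylcycloheptane-1,3-dione | CC1C(=O)CCCCC1=O | intermediate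
4 | acrolein | C=CC=O | starting material
5 | 2-methyl-2-(3-oxopropyl)cycloheptane-1,3-dione | CC1(CCC=O)C(=O)CCCCC1=O | intermediate
6 | (1S,5R)-5-hydroxy-1-methylperhydroazulene-4,10-dione, cis-fused ketol (route numbering) | O=C1CCCC[C@@]2(O)[C@]1(C)CCC2=O | intermediate
7 | (1S)-enedione, C4=O conjugated to C5=C6, C10=O (route numbering) | O=C1CCCC=C2[C@]1(C)CCC2=O | intermediate
8 | (1S)-10,10-ethylenedioxy enone (route numbering) | C12(OCCO1)CCCC=C3[C@]2(C)CCC3=O | intermediate
9 | (1S,4S)-4β-hydroxy allylic alcohol, C5=C6, C10 dioxolane (route numbering) | C12(OCCO1)CCCC=C3[C@]2(C)CC[C@@H]3O | intermediate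
10 | 6α-dihydroboryl 4-O-dihydroboryl adduct of 9 (alkylborane) | C12(OCCO1)CCC[C@H]([BH2])[C@@H]3[C@]2(C)CC[C@@H]3O[BH2] | intermediate
11 | (1S,4S,5S,6S)-4β,6α-diol, 5α-H, C10 dioxolane (route numbering) | C12(OCCO1)CCC[C@H](O)[C@@H]3[C@]2(C)CC[C@@H]3O | intermediate
12 | (1S,4S,5R,6S)-6α-(tert-butyldimethylsilyloxy)-4β-ol, C10 dioxolane (route numbering) | C12(OCCO1)CCC[C@H](O[Si](C)(C)C(C)(C)C)[C@@H]3[C@]2(C)CC[C@@H]3O | intermediate
13 | (1S,5S,6S)-6α-(tert-butyldimethylsilyloxy)-4-ketone, 5α-H, C10 dioxolane (route numbering) | C12(OCCO1)CCC[C@H](O[Si](C)(C)C(C)(C)C)[C@@H]3[C@]2(C)CCC3=O | intermediate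
14 | isopropylmagnesium chloride | CC(C)[Mg]Cl | starting material
15 | (1S,4R,5S,6S)-4β-hydroxy-4α-isopropyl-6α-(tert-butyldimethylsilyloxy), C10 dioxolane (route numbering) | C12(OCCO1)CCC[C@H](O[Si](C)(C)C(C)(C)C)[C@@H]3[C@]2(C)CC[C@@]3(O)C(C)C | intermediate
16 | (1S,4R,5S,6S)-4β,6α-dihydroxy-4α-isopropyl-1-methylperhydroazulen-10-one (route numbering) | O=C1CCC[C@H](O)[C@@H]2[C@]1(C)CC[C@@]2(O)C(C)C | intermediate
17 | 4-hydroxybenzoic acid | OC(=O)c1ccc(O)cc1 | starting material
18 | tert-butyldimethylsilyl 4-(tert-butyldimethylsilyloxy)benzoate | CC(C)(C)[Si](C)(C)OC(=O)c1ccc(O[Si](C)(C)C(C)(C)C)cc1 | intermediate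
19 | 4-(tert-butyldimethylsilyloxy)benzoic acid | OC(=O)c1ccc(O[Si](C)(C)C(C)(C)C)cc1 | intermediate
20 | (1S,4R,5S,6S)-6-O-[4-(tert-butyldimethylsilyloxy)benzoyl] 10-ketone (route numbering) | O=C1CCC[C@H](OC(=O)c3ccc(O[Si](C)(C)C(C)(C)C)cc3)[C@@H]2[C@]1(C)CC[C@@]2(O)C(C)C | intermediate
21 | (1S,4R,5S,6S)-C8=C9 enone of 20 (route numbering) | O=C1C=CC[C@H](OC(=O)c3ccc(O[Si](C)(C)C(C)(C)C)cc3)[C@@H]2[C@]1(C)CC[C@@]2(O)C(C)C | intermediate
22 | methyllithium | [Li]C | starting material
23 | (1S,4R,5S,6S)-8-methyl 10-ketone, C8 epimers (route numbering) | O=C1CC(C)C[C@H](OC(=O)c3ccc(O[Si](C)(C)C(C)(C)C)cc3)[C@@H]2[C@]1(C)CC[C@@]2(O)C(C)C | intermediate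
24 | (1S,4R,5S,6S)-8-methyl C8=C9 enone (route numbering) | O=C1C=C(C)C[C@H](OC(=O)c3ccc(O[Si](C)(C)C(C)(C)C)cc3)[C@@H]2[C@]1(C)CC[C@@]2(O)C(C)C | intermediate
25 | (1S,4R,5S,6S,10R)-10α-allylic alcohol (route numbering) | O[C@@H]1C=C(C)C[C@H](OC(=O)c3ccc(O[Si](C)(C)C(C)(C)C)cc3)[C@@H]2[C@]1(C)CC[C@@]2(O)C(C)C | intermediate
26 | angelic acid, (Z)-2-methylbut-2-enoic acid | C/C=C(/C)C(=O)O | starting material
27 | (Z)-2-methylbut-2-enoic 2,4,6-trichlorobenzoic anhydride | C/C=C(/C)C(=O)OC(=O)c1c(Cl)cc(Cl)cc1Cl | intermediate
28 | (1S,4R,5S,6S,10R)-10-angelate 6-[4-(tert-butyldimethylsilyloxy)benzoate] (route numbering) | C/C=C(/C)C(=O)O[C@@H]1C=C(C)C[C@H](OC(=O)c3ccc(O[Si](C)(C)C(C)(C)C)cc3)[C@@H]2[C@]1(C)CC[C@@]2(O)C(C)C | intermediate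
29 | CNP0273650.2 | C/C=C(/C)C(=O)O[C@@H]1C=C(C)C[C@H](OC(=O)c2ccc(O)cc2)[C@@H]2[C@]1(C)CC[C@@]2(O)C(C)C | target

**Step count and risks**

Total step count: 19. Longest linear sequence: 18 steps (steps 1–11 and 13–19, from cycloheptane-1,3-dione); step 12 is a one-step side branch.

Most likely to fail, in order:

Step 7. The risk is poor facial selectivity in the hydroboration. The pseudo-axial dioxolane oxygen at C10 crowds the α face, so borane may add partly or mainly from the β face, which would invert C5 and C6 together and give the cis ring fusion. The fallback enforces the face with a removable blocking group instead of relying on the intrinsic bias. It sets out from 9, which is silylated (TBSOTf, 2,6-lutidine, CH2Cl2, −78 °C) to the 4β-silyl ether F1, where the bulky silyloxy group next to C6 shields the β face. Hydroboration–oxidation of F1 (BH3·SMe2; NaOH, H2O2) should give the 6α-alcohol F2, and TBAF in THF removes the silyl group to come back to the route at 11.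

Step 17. The risk is insufficient catalyst control at the hindered enone flanked by quaternary C1, so that hydride adds mainly anti to the angular methyl and the C10 configuration comes out inverted. The fallback accepts the substrate-controlled sense and inverts it in the esterification. It sets out from 24, which is reduced without a chiral catalyst (NaBH4, CeCl3·7H2O, MeOH, −40 °C) to the 10β-alcohol F3. Mitsunobu esterification with angelic acid 26 (PPh3, DIAD, toluene, 0 → 23 °C) then displaces the activated oxygen with inversion and comes back to the route at 28, skipping 25.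

Step 18. The risk is slow acylation of the neopentylic C10 hydroxyl, with Z to E isomerisation of the angeloyl unit on prolonged heating with amine. The fallback builds the Z alkene on the ester instead of transferring it. It sets out from 25, which is esterified with 2-[bis(2,2,2-trifluoroethoxy)phosphoryl]propanoic acid (EDC·HCl, DMAP, CH2Cl2) to the phosphonopropanoate ester F4. A Still–Gennari olefination (KN(SiMe3)2, 18-crown-6, THF, −78 °C, acetaldehyde) is Z-selective and comes back to the route at 28.

**Further compounds**

F1 | step 7 | (1S,4S)-4β-(tert-butyldimethylsilyloxy) allylic ether of 9, C5=C6, C10 dioxolane (route numbering) | C12(OCCO1)CCCC=C3[C@]2(C)CC[C@@H]3O[Si](C)(C)C(C)(C)C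
F2 | step 7 | (1S,4S,5S,6S)-4β-(tert-butyldimethylsilyloxy)-6α-ol, 5α-H, C10 dioxolane (route numbering) | C12(OCCO1)CCC[C@H](O)[C@@H]3[C@]2(C)CC[C@@H]3O[Si](C)(C)C(C)(C)C
F3 | step 17 | (1S,4R,5S,6S,10S)-10β-allylic alcohol, C10 epimer of 25 (route numbering) | O[C@H]1C=C(C)C[C@H](OC(=O)c3ccc(O[Si](C)(C)C(C)(C)C)cc3)[C@@H]2[C@]1(C)CC[C@@]2(O)C(C)C
F4 | step 18 | 10-O-{2-[bis(2,2,2-trifluoroethoxy)phosphoryl]propanoyl} ester of 25 (route numbering) | CC(C(=O)O[C@@H]1C=C(C)C[C@H](OC(=O)c3ccc(O[Si](C)(C)C(C)(C)C)cc3)[C@@H]2[C@]1(C)CC[C@@]2(O)C(C)C)P(=O)(OCC(F)(F)F)OCC(F)(F)F
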